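## The problem

The target, 5-(2,4,6-trihydroxyphenoxy)-4-(3,4,5-trihydroxyphenoxy)benzene-1,2,3-triol (20), has three benzene rings, two diaryl ether oxygens, nine free phenolic hydroxyls and no stereocenter. The task is therefore one of connectivity and regiochemistry only. The two ether oxygens sit on neighbouring carbons of the central ring B: B1 carries ring A (a phloroglucinol ring bound through its position 1, between two hydroxylated carbons) and B6 carries ring C (a pyrogallol-type ring bound through its position 1). B3, B4 and B5 are hydroxylated and B2 is the only CH of ring B. Both ether bonds are crowded and join electron-rich rings; the B6 oxygen in particular lies between the B1 oxygen and the B5 oxygen, so plain nucleophilic aromatic substitution is excluded and a copper coupling at B6 is the weakest link of any conventional plan. The free nonaphenol (one 1,3,5-triol ring, two 1,2,3-triol rings) is oxidized by air, fastest in base, so all hydroxyls must travel as ethers and be released last under acidic, oxygen-free conditions. Ring C offers the opening: positions 1 (ether oxygen) and 4 (hydroxyl) are para, positions 3 and 5 are oxygenated and positions 2 and 6 are CH. This is the pattern of a carbene complex benzannulation in which the carbene carbon, already bound to the B6 oxygen, becomes position 1, a carbonyl ligand becomes position 4, a terminal ynol ether supplies positions 2 and 3, and a 2-alkoxyvinyl group supplies positions 5 and 6.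

## Retrosynthesis

**20 to 19.** The last disconnection cuts eight O–alkyl bonds: six O–methyl bonds on rings A and B and two O–ethyl bonds at positions 3 and 5 of ring C. The ethyl groups are the residue of the two C2 building blocks of ring C and need a Lewis-acid dealkylation in any case. Methyl is therefore chosen for rings A and B so that one reagent removes everything; benzyl ethers would add a hydrogenolysis without saving that step. Compound 19 has the full skeleton but is stable to air and chromatography. The forward step must cleave alkyl–oxygen bonds only and leave both aryl–oxygen–aryl bridges.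

**19 to 16 and 17.** Ring C is opened at its bonds 1–2, 3–4 and 4–5. Position 1 goes back to the carbene carbon of the chromium complex 16, positions 5 and 6 to its 2-ethoxyvinyl arm, position 4 to a carbonyl ligand, and positions 2 and 3 to ethoxyacetylene 17. The neighbouring cut, a direct copper coupling of phenol 9 with a 3,4,5-trioxygenated aryl halide, is one step shorter and that must be granted. It asks a phenol with two ortho substituents to meet an unactivated, electron-rich aryl halide. In the carbene route the same oxygen is bound to a strongly electrophilic non-aromatic carbon and the ring is grown around it. Compound 16 holds only rings A and B. The forward reaction must insert the alkyne with ethoxy next to the carbonyl-derived carbon and must incorporate CO rather than close a five-membered ring.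

**16 to 14 and 9.** The O–C(carbene) bond is cut, giving the acylchromate salt 14 and the A–B phenol 9. An aryl group cannot be put on the acylate oxygen by alkylation, so the bond has to be made in the opposite sense, by activating the acylate as a mixed anhydride and letting the phenol displace carboxylate. Compound 9 is an ordinary, storable phenol. The forward step must be fast enough at low temperature to outrun decomposition of the activated carbene.

**14 to 10 and 11.** The bond between the vinyl alpha carbon and the acyl carbon is cut, giving (Z)-1-bromo-2-ethoxyethene 10 and Cr(CO)6 11, both commercial. This is the standard entry to acylmetalates and builds the whole C3 arm in one operation. The forward step needs a vinyllithium that survives until it has added to a carbonyl ligand.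

**9 to 7.** The B6–O bond is traced to a B6–CHO bond (aryl migration to oxygen). The formyl group serves twice: it is a masked hydroxyl, and as an ortho carbonyl it activates the neighbouring carbon–halogen bond for the ether coupling that precedes it. Direct hydroxylation of an A–B ether lacking the B6 substituent was rejected, because electrophiles and bases would attack ring A, whose two CH positions each lie between two methoxy groups. The oxidation must take the aldehyde before a peracid attacks ring A.

**7 to 3 and 6.** The B1–O bond is cut with the oxygen staying on ring A, giving bromoaldehyde 3 and 2,4,6-trimethoxyphenol 6. The reverse polarity would put the halogen on ring A between two methoxy groups and the hydroxyl on ring B next to the formyl group. That pairs a hindered, electron-rich halide with a deactivated, chelating phenol, the worst combination for copper. In the chosen polarity the halide has one ortho substituent, and that one is activating. Both fragments are single rings.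

**3 to 1, and 6 to 4.** Compound 3 loses its formyl carbon to give commercial 5-bromo-1,2,3-trimethoxybenzene 1, whose two free positions are equivalent, so formylation has no regiochemical choice. Compound 6 goes back to commercial 2,4,6-trimethoxybenzaldehyde 4 by the same aldehyde-to-phenol oxidation used for 9.

## Roads not taken

**Alternative 1:** The cut removes two C–O bonds, at B4 and at position 4 of ring C, from a resorcinol-type diaryl ether A2 (B1 oxygen silylated, four methoxymethyl ethers). Forward, A2 would be lithiated twice with an alkyllithium, each time at the CH between two methoxymethoxy groups, then borylated and oxidized to the bis-phenol A1.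
- Merits: every reaction is routine, the metalation sites are unambiguous, and two hydroxyls arrive in one operation.
- Weak points: the step closes no ring and makes neither ether bridge. A2 still needs a coupling at the doubly flanked B6 oxygen, and ring A must later be attached at B1 by a second coupling with a 2,4,6-trioxygenated partner, the hardest ether coupling of all. Three kinds of protecting group are needed, and A1 carries two 2,6-dioxygenated phenols that peroxide can over-oxidize.
- Comparison: step for step this road is more certain than the chosen plan, which rests on an untested benzannulation. The chosen plan sets against it a much shorter sequence and the removal of the B6 coupling from the list of aromatic substitutions.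

**Alternative 2:** Ring B is cut at B2–B3 and B1–B6 into the cyclobutenone A4, which already carries the ring C oxygen, and the aryl ynol ether A5, which carries ring A. Forward, heating opens A4 to a vinylketene, A5 adds across it, and a second ring opening and six-electron closure give the ring B phenol A3.
- Merits: both ether oxygens are attached at non-aromatic carbons, the plan is more convergent, and cyclobutenone–alkyne benzannulations with ynol ethers are established. Its key step therefore stands on firmer precedent than step 7.
- Weak points: A4 requires a squaric acid diester to be desymmetrized (one aryloxy, one methoxy) and then reduced at one specific carbonyl, a regiochemical problem with no obvious bias. A5 takes two further steps, and an aryloxyalkyne is a weaker nucleophile toward the ketene than an alkoxy- or siloxyalkyne.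
- Comparison: in ambition this is the better idea, since it solves both bridges at once. The chosen plan sets against it building blocks that are commercial or one step away, no regiochemical ambiguity before the key step, and an A–B bridge that is easy anyway once the ortho formyl group assists the coupling.

**Alternative 3:** Ring A is cut at A1–A2 to the aryloxy triketide ester A7. Forward, base-mediated intramolecular Claisen condensation of the aryloxy-bearing C6 onto the ester would give the phloroglucinol A6.
- Merits: it follows the biosynthetic logic, delivers ring A unprotected, and makes the crowded A1–O bond beforehand as a simple alkyl aryl ether.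
- Weak points: 3,5-dioxo esters prefer to lactonize to pyrones or to close by aldol reaction, and the required carbanion at C6 must form in the presence of the more acidic C2 and C4 methylenes. The B6–O–ring C bridge, the harder of the two, is left to a conventional coupling.
- Comparison: this road spends its key step on the bridge that the chosen plan expects to form without trouble and leaves the difficult one untouched. It would be the better choice only if the A–B coupling of step 3 failed.

Key step: step 7

Assumption: the 2-ethoxyvinyl group is drawn Z in 12 to 16, as inherited from 10 with retention; its geometry is without consequence because that carbon becomes aromatic in step 7.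

## Route

Step 1
Reactants: 1 5-bromo-1,2,3-trimethoxybenzene
Product: 3 6-bromo-2,3,4-trimethoxybenzaldehyde, via alpha-chloro ether 2 (not isolated)
Conditions: Cl2CHOMe, TiCl4, CH2Cl2, −10 to 0 °C; then ice/H2O
Reagents that add atoms: dichloromethyl methyl ether, COC(Cl)Cl; water, O
Why: Rieche formylation; the two free positions of 1 are equivalent, each ortho to one methoxy group and para to another, so a single aldehyde should form, and the low temperature limits TiCl4-induced cleavage of the methoxy group next to the new carbonyl.

Step 2
Reactants: 4 2,4,6-trimethoxybenzaldehyde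
Product: 6 2,4,6-trimethoxyphenol, via aryl formate 5 (not isolated)
Conditions: mCPBA (1.05 equiv), CH2Cl2, 0 °C to rt; aq NaHCO3 wash; then K2CO3 (cat.), MeOH, rt, Ar
Reagents that add atoms: mCPBA (3-chloroperoxybenzoic acid), OOC(=O)c1cccc(Cl)c1
Why: Baeyer–Villiger oxidation in which the aryl group migrates because two ortho and one para methoxy groups make it the better migrating group, followed by methanolysis of the formate (overall a Dakin-type conversion of ArCHO to ArOH).

Step 3
Reactants: 3 6-bromo-2,3,4-trimethoxybenzaldehyde; 6 2,4,6-trimethoxyphenol
Product: 7 2,3,4-trimethoxy-6-(2,4,6-trimethoxyphenoxy)benzaldehyde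
Conditions: CuI (10 mol %), picolinic acid (20 mol %), K3PO4 (2 equiv), DMSO, 90 °C, Ar
Reagents that add atoms: none
Why: Ullmann-type diaryl ether synthesis with a ligand system suited to ortho-substituted phenols; the bromide of 3 has only one ortho substituent, and that formyl group activates the carbon–bromine bond.

Step 4
Reactants: 7 2,3,4-trimethoxy-6-(2,4,6-trimethoxyphenoxy)benzaldehyde
Product: 9 2,3,4-trimethoxy-6-(2,4,6-trimethoxyphenoxy)phenol, via aryl formate 8 (not isolated)
Conditions: mCPBA (1.1 equiv), CH2Cl2, 0 °C; aq NaHCO3 wash; then K2CO3 (cat.), MeOH, rt
Reagents that add atoms: mCPBA (3-chloroperoxybenzoic acid), OOC(=O)c1cccc(Cl)c1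
Why: Baeyer–Villiger oxidation with aryl migration, favoured by the ortho methoxy, ortho aryloxy and para methoxy groups, then formate methanolysis; a near-stoichiometric amount of peracid at 0 °C should spare the electron-rich ring A.

Step 5
Reactants: 10 (Z)-1-bromo-2-ethoxyethene; 11 chromium hexacarbonyl, Cr(CO)6
Product: 14 tetramethylammonium pentacarbonyl[(Z)-3-ethoxy-1-oxidoprop-2-en-1-ylidene]chromate, via (Z)-2-ethoxyvinyllithium 12 (not isolated), via lithium acylchromate 13 (not isolated)
Conditions: n-BuLi, Et2O, −78 °C; Cr(CO)6, THF, −78 to −20 °C; then Me4NBr, H2O, 0 °C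
Reagents that add atoms: tetramethylammonium bromide, C[N+](C)(C)C.[Br-]
Why: Lithium–bromine exchange with retention gives the Z vinyllithium, in which lithium and ethoxy are syn so that beta-elimination is slow; its addition to a carbonyl ligand is the Fischer acylmetalate synthesis, and cation exchange gives a salt that can be stored and dissolved in CH2Cl2.

Step 6
Reactants: 14 tetramethylammonium pentacarbonyl[(Z)-3-ethoxy-1-oxidoprop-2-en-1-ylidene]chromate; 9 2,3,4-trimethoxy-6-(2,4,6-trimethoxyphenoxy)phenol
Product: 16 pentacarbonyl{[(Z)-2-ethoxyethenyl][2,3,4-trimethoxy-6-(2,4,6-trimethoxyphenoxy)phenoxy]carbene}chromium, via acetoxycarbene complex 15 (not isolated)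
Conditions: 14 (1.5 equiv), AcBr (1.4 equiv), CH2Cl2, −40 °C; then 9 (1.0 equiv), −40 to 0 °C
Reagents that add atoms: none
Why: O-acylation of the acylchromate gives the acetoxycarbene complex, and the phenol displaces acetate at the carbene carbon by addition–elimination (the acyloxycarbene route to alkoxy- and aryloxycarbene complexes); acetyl bromide is kept below the amount of 14 so that none is left to acetylate 9, and the low temperature allows for the thermal lability of 15.

Step 7
Reactants: 16 pentacarbonyl{[(Z)-2-ethoxyethenyl][2,3,4-trimethoxy-6-(2,4,6-trimethoxyphenoxy)phenoxy]carbene}chromium; 17 ethoxyacetylene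
Product: 19 2,6-diethoxy-4-[2,3,4-trimethoxy-6-(2,4,6-trimethoxyphenoxy)phenoxy]phenol, via tricarbonylchromium arene complex 18 (not isolated)
Conditions: 17 (3 equiv, slow addition), THF, 50 °C, Ar; then air, MeCN, rt
Reagents that add atoms: none
Why: Proposed new method: loss of one CO from zerovalent chromium in 16 lets 17 insert into the chromium–carbene bond, the old carbene carbon (ring C position 1, already carrying the B6 oxygen) bonding to the CH terminus (position 2) while the ethoxy-bearing carbon (position 3) stays on chromium; CO insertion at that carbon gives the vinylketene (bond 3–4). Ring C then closes by six-electron disrotatory electrocyclization of the ketene carbon onto the ethoxyvinyl beta carbon (bond 4–5), and the cyclohexadienone tautomerizes to the phenol, held as the Cr(CO)3 complex 18 until air releases 19. The closest known reaction type is the Dötz benzannulation of alkoxy- and aryloxy(alkenyl)carbene complexes of Cr(CO)5 with terminal alkynes; what has not been shown is an ynol ether as the alkyne together with a 2-alkoxyvinyl arm. The step needs one regiochemistry, ethoxy next to the carbonyl-derived carbon, and two effects point the same way: the larger alkyne substituent ends next to that carbon as with every terminal alkyne, and the nucleophilic CH carbon of the ynol ether is the one that attacks the electrophilic carbene carbon. Should insertion occur in this polar way without prior CO loss, the product is a 1-ethoxydienylcarbene complex of the same connectivity, a class known to close to ortho-alkoxyphenols through the same ketene on heating or irradiation. It also needs CO insertion to beat five-membered ring formation, which the aryloxy group favours because it is a weaker donor than alkoxy and offsets the donor effect of the beta-ethoxy group. No stereocenter is formed and the Z geometry of the vinyl group is lost on aromatization. Slow addition of 17 limits its oligomerization, and no oxidant stronger than air is used at work-up because 19 is a hydroquinone monoaryl ether that a strong oxidant would turn into the quinone with loss of 9.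

Step 8
Reactants: 19 2,6-diethoxy-4-[2,3,4-trimethoxy-6-(2,4,6-trimethoxyphenoxy)phenoxy]phenol
Product: 20 5-(2,4,6-trihydroxyphenoxy)-4-(3,4,5-trihydroxyphenoxy)benzene-1,2,3-triol
Conditions: BBr3 (excess), CH2Cl2, −78 °C to rt, Ar; then degassed H2O, 0 °C
Reagents that add atoms: none
Why: Lewis-acid ether cleavage: BBr3 binds each alkyl aryl ether oxygen and bromide attacks the methyl or ethyl carbon, whereas the two diaryl ether oxygens offer no sp3 carbon and should stay intact; the acidic, non-oxidizing medium suits the air-sensitive nonaphenol.

## Compound list

1 | 5-bromo-1,2,3-trimethoxybenzene | COc1cc(Br)cc(OC)c1OC | starting material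
2 | 1-bromo-2-[chloro(methoxy)methyl]-3,4,5-trimethoxybenzene (alpha-chloro ether, racemic) | COC(Cl)c1c(Br)cc(OC)c(OC)c1OC | intermediate
3 | 6-bromo-2,3,4-trimethoxybenzaldehyde | O=Cc1c(Br)cc(OC)c(OC)c1OC | intermediate
4 | 2,4,6-trimethoxybenzaldehyde | COc1cc(OC)c(C=O)c(OC)c1 | starting material
5 | 2,4,6-trimethoxyphenyl formate | O=COc1c(OC)cc(OC)cc1OC | intermediate
6 | 2,4,6-trimethoxyphenol | Oc1c(OC)cc(OC)cc1OC | intermediate
7 | 2,3,4-trimethoxy-6-(2,4,6-trimethoxyphenoxy)benzaldehyde | O=Cc1c(Oc2c(OC)cc(OC)cc2OC)cc(OC)c(OC)c1OC | intermediate
8 | 2,3,4-trimethoxy-6-(2,4,6-trimethoxyphenoxy)phenyl formate | O=COc1c(Oc2c(OC)cc(OC)cc2OC)cc(OC)c(OC)c1OC | intermediate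
9 | 2,3,4-trimethoxy-6-(2,4,6-trimethoxyphenoxy)phenol | Oc1c(OC)c(OC)c(OC)cc1Oc1c(OC)cc(OC)cc1OC | intermediate
10 | (Z)-1-bromo-2-ethoxyethene | CCO/C=C\Br | starting material
11 | chromium hexacarbonyl, Cr(CO)6 | O=C=[Cr](=C=O)(=C=O)(=C=O)(=C=O)=C=O | starting material
12 | (Z)-2-ethoxyvinyllithium | CCO/C=C\[Li] | intermediate
13 | lithium pentacarbonyl[(Z)-3-ethoxy-1-oxidoprop-2-en-1-ylidene]chromate | [Li+].[O-]C(/C=C\OCC)=[Cr](=C=O)(=C=O)(=C=O)(=C=O)=C=O | intermediate
14 | tetramethylammonium pentacarbonyl[(Z)-3-ethoxy-1-oxidoprop-2-en-1-ylidene]chromate | C[N+](C)(C)C.[O-]C(/C=C\OCC)=[Cr](=C=O)(=C=O)(=C=O)(=C=O)=C=O | intermediate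
15 | pentacarbonyl{acetoxy[(Z)-2-ethoxyethenyl]carbene}chromium | CC(=O)OC(/C=C\OCC)=[Cr](=C=O)(=C=O)(=C=O)(=C=O)=C=O | intermediate
16 | pentacarbonyl{[(Z)-2-ethoxyethenyl][2,3,4-trimethoxy-6-(2,4,6-trimethoxyphenoxy)phenoxy]carbene}chromium | O=C=[Cr](=C=O)(=C=O)(=C=O)(=C=O)=C(/C=C\OCC)Oc1c(OC)c(OC)c(OC)cc1Oc1c(OC)cc(OC)cc1OC | intermediate
17 | ethoxyacetylene | CCOC#C | starting material
18 | tricarbonyl(η6-arene)chromium complex of 19, chromium on ring C (the Cr(CO)3 fragment is written as a separate component because the η6 bond has no valence-bond notation) | CCOc1cc(Oc2c(OC)c(OC)c(OC)cc2Oc2c(OC)cc(OC)cc2OC)cc(OCC)c1O.O=C=[Cr](=C=O)=C=O | intermediate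
19 | 2,6-diethoxy-4-[2,3,4-trimethoxy-6-(2,4,6-trimethoxyphenoxy)phenoxy]phenol | Oc1c(OCC)cc(Oc2c(OC)c(OC)c(OC)cc2Oc2c(OC)cc(OC)cc2OC)cc1OCC | intermediate
20 | 5-(2,4,6-trihydroxyphenoxy)-4-(3,4,5-trihydroxyphenoxy)benzene-1,2,3-triol | Oc1cc(O)c(Oc2cc(O)c(O)c(O)c2Oc2cc(O)c(O)c(O)c2)c(O)c1 | target

## Step count and risks

Total steps: 8. Longest linear sequence: 6 steps (1 → 3 → 7 → 9 → 16 → 19 → 20; steps 1, 3, 4, 6, 7, 8).

**Step 7 (key step, the one proposed as a new method).**
- Most likely failure: the ynol ether is consumed without CO being built in. The beta-ethoxy group makes the alkenyl arm a donor and the ynol ether is a strong nucleophile, so three diversions are possible: polar insertion followed by five-membered ring closure, [2+2] addition to the push–pull alkene, or oligomerization of 17. Solvolytic loss of the aryloxy group from the electrophilic carbene carbon is a second hazard.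
- Fallback (known chemistry): it sets out from 9. CuI-catalysed Ullmann coupling (picolinic acid, K3PO4, DMSO, 90 °C) with commercial 4-bromo-2,6-dimethoxybenzaldehyde, whose bromine has no ortho substituent and is activated by the para formyl group, should give 2,6-dimethoxy-4-[2,3,4-trimethoxy-6-(2,4,6-trimethoxyphenoxy)phenoxy]benzaldehyde F1. Baeyer–Villiger oxidation with mCPBA then gives the aryl formate F2, and methanolysis gives 2,6-dimethoxy-4-[2,3,4-trimethoxy-6-(2,4,6-trimethoxyphenoxy)phenoxy]phenol F3, the dimethyl analogue of 19. BBr3 under the conditions of step 8 cleaves its eight methyl ethers, and the fallback rejoins the route at 20.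

**Step 6.**
- Most likely failure: capture of the acetoxycarbene complex 15 by the doubly ortho-substituted phenol 9 is too slow, so that thermal decomposition of 15 or attack at the beta carbon with loss of ethoxide takes over.
- Fallback: it sets out from 9 and gives up the carbene. CuI-catalysed coupling (picolinic acid, K3PO4, DMSO, 90 °C) with commercial 5-iodo-1,2,3-trimethoxybenzene should give 1,2,3-trimethoxy-4-(3,4,5-trimethoxyphenoxy)-5-(2,4,6-trimethoxyphenoxy)benzene F4. BBr3 cleaves its nine methyl ethers, and the fallback rejoins the route at 20.

**Step 3.**
- Most likely failure: oxidative degradation of the very electron-rich phenol 6 in the presence of copper, or coupling so slow (two ortho methoxy groups) that reductive loss of bromine from 3 competes.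
- Fallback: it sets out from 6 and replaces copper catalysis by nucleophilic aromatic substitution. Commercial 5-fluoro-1,2,3-trimethoxybenzene is formylated as in step 1, through the alpha-chloro ether 1-[chloro(methoxy)methyl]-2-fluoro-4,5,6-trimethoxybenzene F5, to 6-fluoro-2,3,4-trimethoxybenzaldehyde F6. The phenoxide of 6 (K2CO3, DMSO, 120 °C, Ar) then displaces the fluoride ortho to the formyl group, and the fallback rejoins the route at 7.

**Step 8.**
- Most likely failure: incomplete cleavage of the two ethyl ethers and of methoxy groups lying between two substituents, together with oxidative loss of the free nonaphenol during aqueous isolation and chromatography.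
- Fallback: it sets out from 19. After the BBr3 treatment the crude 20 is not purified but acetylated at once (Ac2O, pyridine) to 5-(2,4,6-triacetoxyphenoxy)-4-(3,4,5-triacetoxyphenoxy)benzene-1,2,3-triyl triacetate F7. This ester is stable to air and can be chromatographed free of partly dealkylated material. Acid methanolysis (HCl in degassed MeOH) removes the nine acetyl groups, and the fallback rejoins the route at 20.

## Further compounds

F1 | step 7 | 2,6-dimethoxy-4-[2,3,4-trimethoxy-6-(2,4,6-trimethoxyphenoxy)phenoxy]benzaldehyde | O=Cc1c(OC)cc(Oc2c(OC)c(OC)c(OC)cc2Oc2c(OC)cc(OC)cc2OC)cc1OC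
F2 | step 7 | 2,6-dimethoxy-4-[2,3,4-trimethoxy-6-(2,4,6-trimethoxyphenoxy)phenoxy]phenyl formate | O=COc1c(OC)cc(Oc2c(OC)c(OC)c(OC)cc2Oc2c(OC)cc(OC)cc2OC)cc1OC
F3 | step 7 | 2,6-dimethoxy-4-[2,3,4-trimethoxy-6-(2,4,6-trimethoxyphenoxy)phenoxy]phenol | Oc1c(OC)cc(Oc2c(OC)c(OC)c(OC)cc2Oc2c(OC)cc(OC)cc2OC)cc1OC
F4 | step 6 | 1,2,3-trimethoxy-4-(3,4,5-trimethoxyphenoxy)-5-(2,4,6-trimethoxyphenoxy)benzene | COc1cc(OC)c(Oc2cc(OC)c(OC)c(OC)c2Oc2cc(OC)c(OC)c(OC)c2)c(OC)c1
F5 | step 3 | 1-[chloro(methoxy)methyl]-2-fluoro-4,5,6-trimethoxybenzene (racemic) | COC(Cl)c1c(F)cc(OC)c(OC)c1OC
F6 | step 3 | 6-fluoro-2,3,4-trimethoxybenzaldehyde | O=Cc1c(F)cc(OC)c(OC)c1OC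
F7 | step 8 | 5-(2,4,6-triacetoxyphenoxy)-4-(3,4,5-triacetoxyphenoxy)benzene-1,2,3-triyl triacetate | CC(=O)Oc1cc(OC(C)=O)c(Oc2cc(OC(C)=O)c(OC(C)=O)c(OC(C)=O)c2Oc2cc(OC(C)=O)c(OC(C)=O)c(OC(C)=O)c2)c(OC(C)=O)c1
A1 | alternative 1 | 3-[4-hydroxy-3,5-bis(methoxymethoxy)phenoxy]-2,6-bis(methoxymethoxy)-4-[(triisopropylsilyl)oxy]phenol | CC(C)[Si](C(C)C)(C(C)C)Oc1cc(OCOC)c(O)c(OCOC)c1Oc1cc(OCOC)c(O)c(OCOC)c1
A2 | alternative 1 | {2-[3,5-bis(methoxymethoxy)phenoxy]-3,5-bis(methoxymethoxy)phenoxy}tri(propan-2-yl)silane | CC(C)[Si](C(C)C)(C(C)C)Oc1cc(OCOC)cc(OCOC)c1Oc1cc(OCOC)cc(OCOC)c1
A3 | alternative 2 | 2-[(tert-butyldimethylsilyl)oxy]-3-methoxy-5-(2,4,6-trimethoxyphenoxy)-4-(3,4,5-trimethoxyphenoxy)phenol | Oc1cc(Oc2c(OC)cc(OC)cc2OC)c(Oc2cc(OC)c(OC)c(OC)c2)c(OC)c1O[Si](C)(C)C(C)(C)C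
A4 | alternative 2 | 4-[(tert-butyldimethylsilyl)oxy]-3-methoxy-2-(3,4,5-trimethoxyphenoxy)cyclobut-2-en-1-one (racemic) | O=C1C(Oc2cc(OC)c(OC)c(OC)c2)=C(OC)C1O[Si](C)(C)C(C)(C)C
A5 | alternative 2 | 2-(ethynyloxy)-1,3,5-trimethoxybenzene | C#COc1c(OC)cc(OC)cc1OC
A6 | alternative 3 | 2-[3,4,5-trimethoxy-2-(3,4,5-trimethoxyphenoxy)phenoxy]benzene-1,3,5-triol | Oc1cc(O)c(Oc2cc(OC)c(OC)c(OC)c2Oc2cc(OC)c(OC)c(OC)c2)c(O)c1
A7 | alternative 3 | methyl 3,5-dioxo-6-[3,4,5-trimethoxy-2-(3,4,5-trimethoxyphenoxy)phenoxy]hexanoate | COC(=O)CC(=O)CC(=O)COc1cc(OC)c(OC)c(OC)c1Oc1cc(OC)c(OC)c(OC)c1
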